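**Retrosynthetic overview**

1. Last disconnection: the C2–H bond of the all-cis tetrahydrofuran (O1; C2 on the central guaiacyl ring; C3 and C4 methyl-bearing; C5 on a 3,4-dimethoxyphenyl ring), by hydride reduction of the cyclic oxocarbenium ion of an acyclic γ-hydroxy aryl ketone. This is the only ring formed, and it is formed last.
2. Key disconnection: both 3,4-dimethoxyphenyl–CH(O) bonds at once (aryl C1 to the side-chain carbinol carbon C7, and aryl C1 to ring C5), leading back to a keto dialdehyde and two equivalents of one 3,4-dimethoxyphenyltitanium reagent.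
3. Enabling feature: the two outer rings are identical 3,4-dimethoxyphenyl groups, each on an oxygen-bearing CH (C7; ring C5) flanked by a stereocentre (C8 with its aryloxy oxygen; ring C4 with its methyl group), so one Felkin–Anh-controlled reagent can set both carbinol centres.
4. The keto dialdehyde comes from an anti-2,3-dimethyl γ-keto acid (CO2H to CHO; side-chain CH2OSi to CHO), made by enantioselective arylative opening of meso-2,3-dimethylsuccinic anhydride with the arylzinc of the central ring.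
5. C8 and its methyl group C9 come from (R)-propane-1,2-diol, joined to 4-bromo-2-methoxyphenol by Mitsunobu inversion.

Key step: step 8

Remark: the γ-hydroxy aryl ketone formed in the key step equilibrates with its cyclic hemiketal; the open form is treated as the isolated compound and the hemiketal as an intermediate of the last step.

**Route**

Step 1
Reactants: 1 (2R)-propane-1,2-diol
Product: 2 (2R)-1-{[tert-butyl(dimethyl)silyl]oxy}propan-2-ol
Conditions: TBSCl (1.0 equiv), imidazole, CH2Cl2, −10 °C to 0 °C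
Reagents that add atoms: tert-butyldimethylsilyl chloride (TBSCl), CC(C)(C)[Si](C)(C)Cl
Why: The primary hydroxyl of the 1,2-diol is silylated much faster than the secondary one (selective monosilylation), and the stereocentre is not involved.

Step 2
Reactants: 2 (2R)-1-{[tert-butyl(dimethyl)silyl]oxy}propan-2-ol; 3 4-bromo-2-methoxyphenol
Product: 4 4-bromo-1-{[(2S)-1-{[tert-butyl(dimethyl)silyl]oxy}propan-2-yl]oxy}-2-methoxybenzene
Conditions: PPh3, DIAD, THF, 0 °C to rt
Reagents that add atoms: none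
Why: Mitsunobu etherification activates the secondary alcohol as an oxyphosphonium ion that the phenoxide displaces by SN2 with inversion, turning the (R)-carbinol into the (S)-aryl ether carbon that becomes C8.

Step 3
Reactants: 5 meso-2,3-dimethylbutanedioic acid
Product: 6 cis-3,4-dimethyloxolane-2,5-dione (meso anhydride)
Conditions: AcCl, reflux
Reagents that add atoms: none
Why: Cyclodehydration of the 1,4-diacid with acetyl chloride gives the five-membered anhydride without touching the α-carbons, so the meso (cis) arrangement of the methyl groups is kept.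

Step 4
Reactants: 4 4-bromo-1-{[(2S)-1-{[tert-butyl(dimethyl)silyl]oxy}propan-2-yl]oxy}-2-methoxybenzene; 6 cis-3,4-dimethyloxolane-2,5-dione
Product: 9 (2S,3R)-4-(4-{[(2S)-1-{[tert-butyl(dimethyl)silyl]oxy}propan-2-yl]oxy}-3-methoxyphenyl)-2,3-dimethyl-4-oxobutanoic acid, via aryllithium 7 (not isolated), via arylzinc triflate 8 (not isolated)
Conditions: 4, n-BuLi, THF, −78 °C; Zn(OTf)2, −78 °C to rt; then 6, [Rh(cod)Cl]2 (cat.), TADDOL-derived phosphoramidite (cat.), DMF, 50 °C; aq. HCl
Reagents that add atoms: none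
Why: Rhodium-catalysed enantioselective arylative desymmetrisation of a meso succinic anhydride with an arylzinc reagent (oxidative addition of monovalent rhodium into one of the two enantiotopic acyl C–O bonds, transmetalation, reductive elimination) should open the ring to the anti-dimethyl keto acid, the chiral phosphoramidite (enantiomer chosen to give the 2S,3R acid) fixing both methyl-bearing stereocentres at once.

Step 5
Reactants: 9 (2S,3R)-4-(4-{[(2S)-1-{[tert-butyl(dimethyl)silyl]oxy}propan-2-yl]oxy}-3-methoxyphenyl)-2,3-dimethyl-4-oxobutanoic acid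
Product: 10 (2R,3S)-1-(4-{[(2S)-1-{[tert-butyl(dimethyl)silyl]oxy}propan-2-yl]oxy}-3-methoxyphenyl)-4-hydroxy-2,3-dimethylbutan-1-one
Conditions: BH3·THF (1.1 equiv), THF, −15 °C to 0 °C; MeOH
Reagents that add atoms: none
Why: Borane reduces a carboxylic acid through its acyloxyborane far faster than a deactivated, α-branched p-alkoxyaryl ketone (chemoselective borane reduction of an acid), and the non-basic medium leaves both stereocentres untouched.

Step 6
Reactants: 10 (2R,3S)-1-(4-{[(2S)-1-{[tert-butyl(dimethyl)silyl]oxy}propan-2-yl]oxy}-3-methoxyphenyl)-4-hydroxy-2,3-dimethylbutan-1-one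
Product: 11 (2R,3S)-4-hydroxy-1-(4-{[(2S)-1-hydroxypropan-2-yl]oxy}-3-methoxyphenyl)-2,3-dimethylbutan-1-one
Conditions: Bu4NF, AcOH, THF, 0 °C to rt
Reagents that add atoms: none
Why: Fluoride-mediated cleavage of the primary silyl ether, buffered with acetic acid so that the ketone α-stereocentre is not enolised.

Step 7
Reactants: 11 (2R,3S)-4-hydroxy-1-(4-{[(2S)-1-hydroxypropan-2-yl]oxy}-3-methoxyphenyl)-2,3-dimethylbutan-1-one
Product: 12 (2S,3R)-4-(3-methoxy-4-{[(2S)-1-oxopropan-2-yl]oxy}phenyl)-2,3-dimethyl-4-oxobutanal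
Conditions: Dess–Martin periodinane (2.5 equiv), NaHCO3, CH2Cl2, 0 °C to rt; used directly
Reagents that add atoms: none
Why: Dess–Martin oxidation converts both primary alcohols into aldehydes under buffered, non-basic conditions that should preserve the three enolisable stereocentres, the γ-hydroxy ketone reacting through its open form because its cyclic hemiketal has no oxidisable hydroxyl.

Step 8
Reactants: 12 (2S,3R)-4-(3-methoxy-4-{[(2S)-1-oxopropan-2-yl]oxy}phenyl)-2,3-dimethyl-4-oxobutanal; 13 4-bromo-1,2-dimethoxybenzene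
Product: 16 (2R,3S,4R)-4-(3,4-dimethoxyphenyl)-1-(4-{[(1R,2S)-1-(3,4-dimethoxyphenyl)-1-hydroxypropan-2-yl]oxy}-3-methoxyphenyl)-4-hydroxy-2,3-dimethylbutan-1-one, via aryllithium 14 (not isolated), via aryltitanium triisopropoxide 15 (not isolated)
Conditions: 13 (3 equiv), n-BuLi, THF, −78 °C; ClTi(OiPr)3, −78 °C to −40 °C; then 12, −78 °C to −20 °C; aq. NH4Cl
Reagents that add atoms: none
Why: Two equivalents of aryltitanium 15 add to the two aldehyde carbons of 12 by four-centre transfer of the aryl group from tetravalent titanium to a titanium-bound carbonyl, so that both 3,4-dimethoxyphenyl–CH(O) bonds (aryl C1 to C7 and aryl C1 to the future ring C5) form in one operation. The closest known reaction type is the non-chelation-controlled (Felkin–Anh) 1,2-addition of organotitanium triisopropoxides to α-alkoxy and α-methyl aldehydes. No ring closes in this step; the tetrahydrofuran closes in step 9 from the γ-hydroxy ketone made here. C7 is controlled by C8: the isopropoxide-saturated titanium cannot chelate the aryloxy oxygen, so the aryl group attacks anti to the C8–O bond in the polar Felkin–Anh transition state and the (7R,8S) erythro (anti) isomer should result. The second carbinol centre is controlled by the adjacent methyl-bearing carbon (future ring C4), where attack anti to the large branched chain and past hydrogen should give the syn isomer that becomes the 4,5-cis ring relationship. The step needs aldehyde-over-ketone chemoselectivity and no enolisation of the three α-stereocentres, and both are secured by the low basicity and weak Lewis acidity of the titanium reagent together with the deactivated, α-branched p-alkoxyaryl ketone.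

Step 9
Reactants: 16 (2R,3S,4R)-4-(3,4-dimethoxyphenyl)-1-(4-{[(1R,2S)-1-(3,4-dimethoxyphenyl)-1-hydroxypropan-2-yl]oxy}-3-methoxyphenyl)-4-hydroxy-2,3-dimethylbutan-1-one
Product: 19 (1R,2S)-1-(3,4-dimethoxyphenyl)-2-{4-[(2S,3R,4S,5R)-5-(3,4-dimethoxyphenyl)-3,4-dimethyloxolan-2-yl]-2-methoxyphenoxy}propan-1-ol, via cyclic hemiketal 17 (not isolated), via oxocarbenium ion 18 (not isolated)
Conditions: Et3SiH, BF3·OEt2, CH2Cl2, −78 °C
Reagents that add atoms: none
Why: BF3·OEt2 ionises the cyclic hemiketal 17 (formed by 5-exo-trig addition of the C4 hydroxyl of 16 to the ketone) to the 2-aryl oxocarbenium ion 18, and Et3SiH delivers hydride to the face opposite the three cis substituents (ring C3 methyl, C4 methyl, C5 aryl), which sets ring C2 and should give the all-cis tetrahydrofuran (reductive deoxygenation of a hemiketal by ionic hydrogenation), while at −78 °C the C7 benzylic alcohol, deactivated by its β-aryloxy group, should stay intact.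

**Compound list**

1 | (2R)-propane-1,2-diol | C[C@@H](O)CO | starting material
2 | (2R)-1-{[tert-butyl(dimethyl)silyl]oxy}propan-2-ol | CC(C)(C)[Si](C)(C)OC[C@@H](C)O | intermediate
3 | 4-bromo-2-methoxyphenol | COc1cc(Br)ccc1O | starting material
4 | 4-bromo-1-{[(2S)-1-{[tert-butyl(dimethyl)silyl]oxy}propan-2-yl]oxy}-2-methoxybenzene | CC(C)(C)[Si](C)(C)OC[C@H](C)Oc1ccc(Br)cc1OC | intermediate
5 | meso-(2R,3S)-2,3-dimethylbutanedioic acid | OC(=O)[C@H](C)[C@H](C)C(=O)O | starting material
6 | cis-(3R,4S)-3,4-dimethyloxolane-2,5-dione (meso) | C[C@H]1C(=O)OC(=O)[C@H]1C | intermediate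
7 | (4-{[(2S)-1-{[tert-butyl(dimethyl)silyl]oxy}propan-2-yl]oxy}-3-methoxyphenyl)lithium | CC(C)(C)[Si](C)(C)OC[C@H](C)Oc1ccc([Li])cc1OC | intermediate
8 | (4-{[(2S)-1-{[tert-butyl(dimethyl)silyl]oxy}propan-2-yl]oxy}-3-methoxyphenyl)zinc trifluoromethanesulfonate | CC(C)(C)[Si](C)(C)OC[C@H](C)Oc1ccc([Zn]OS(=O)(=O)C(F)(F)F)cc1OC | intermediate
9 | (2S,3R)-4-(4-{[(2S)-1-{[tert-butyl(dimethyl)silyl]oxy}propan-2-yl]oxy}-3-methoxyphenyl)-2,3-dimethyl-4-oxobutanoic acid | CC(C)(C)[Si](C)(C)OC[C@H](C)Oc1ccc(C(=O)[C@H](C)[C@H](C)C(=O)O)cc1OC | intermediate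
10 | (2R,3S)-1-(4-{[(2S)-1-{[tert-butyl(dimethyl)silyl]oxy}propan-2-yl]oxy}-3-methoxyphenyl)-4-hydroxy-2,3-dimethylbutan-1-one | CC(C)(C)[Si](C)(C)OC[C@H](C)Oc1ccc(C(=O)[C@H](C)[C@H](C)CO)cc1OC | intermediate
11 | (2R,3S)-4-hydroxy-1-(4-{[(2S)-1-hydroxypropan-2-yl]oxy}-3-methoxyphenyl)-2,3-dimethylbutan-1-one | OC[C@H](C)Oc1ccc(C(=O)[C@H](C)[C@H](C)CO)cc1OC | intermediate
12 | (2S,3R)-4-(3-methoxy-4-{[(2S)-1-oxopropan-2-yl]oxy}phenyl)-2,3-dimethyl-4-oxobutanal | O=C[C@H](C)Oc1ccc(C(=O)[C@H](C)[C@H](C)C=O)cc1OC | intermediate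
13 | 4-bromo-1,2-dimethoxybenzene | COc1ccc(Br)cc1OC | starting material
14 | (3,4-dimethoxyphenyl)lithium | COc1ccc([Li])cc1OC | intermediate
15 | (3,4-dimethoxyphenyl)tri(propan-2-yloxy)titanium | COc1ccc([Ti](OC(C)C)(OC(C)C)OC(C)C)cc1OC | intermediate
16 | (2R,3S,4R)-4-(3,4-dimethoxyphenyl)-1-(4-{[(1R,2S)-1-(3,4-dimethoxyphenyl)-1-hydroxypropan-2-yl]oxy}-3-methoxyphenyl)-4-hydroxy-2,3-dimethylbutan-1-one | COc1ccc([C@@H](O)[C@H](C)Oc2ccc(C(=O)[C@H](C)[C@H](C)[C@@H](O)c3ccc(OC)c(OC)c3)cc2OC)cc1OC | intermediate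
17 | (3R,4S,5R)-5-(3,4-dimethoxyphenyl)-2-(4-{[(1R,2S)-1-(3,4-dimethoxyphenyl)-1-hydroxypropan-2-yl]oxy}-3-methoxyphenyl)-3,4-dimethyloxolan-2-ol (both C2 epimers) | COc1ccc([C@@H](O)[C@H](C)Oc2ccc(C3(O)O[C@@H](c4ccc(OC)c(OC)c4)[C@@H](C)[C@H]3C)cc2OC)cc1OC | intermediate
18 | (3R,4S,5R)-5-(3,4-dimethoxyphenyl)-2-(4-{[(1R,2S)-1-(3,4-dimethoxyphenyl)-1-hydroxypropan-2-yl]oxy}-3-methoxyphenyl)-3,4-dimethyl-4,5-dihydro-3H-furan-1-ium hydroxytrifluoroborate | COc1ccc([C@@H](O)[C@H](C)Oc2ccc(C3=[O+][C@@H](c4ccc(OC)c(OC)c4)[C@@H](C)[C@H]3C)cc2OC)cc1OC.O[B-](F)(F)F | intermediate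
19 | (1R,2S)-1-(3,4-dimethoxyphenyl)-2-{4-[(2S,3R,4S,5R)-5-(3,4-dimethoxyphenyl)-3,4-dimethyloxolan-2-yl]-2-methoxyphenoxy}propan-1-ol | COc1ccc([C@@H](O)[C@H](C)Oc2ccc([C@H]3O[C@@H](c4ccc(OC)c(OC)c4)[C@@H](C)[C@H]3C)cc2OC)cc1OC | target

**Step count and risks**

Total steps: 9. Longest linear sequence: 8 steps (steps 1, 2, 4, 5, 6, 7, 8, 9 from (2R)-propane-1,2-diol); step 3 is a one-step branch.

Steps most likely to fail:

Step 8. The facial bias at the α-methyl aldehyde is the weaker of the two Felkin–Anh controls and may be insufficient. The dialdehyde may also lose configuration by enolisation before the reagent reaches it. Fallback: the two additions are separated and the ring-side carbinol is set by reagent control. Setting out from 10, Dess–Martin oxidation gives the silyl-protected keto aldehyde F1. Catalyst-controlled aryl transfer (3,4-dimethoxyphenylboronic acid, Et2Zn, chiral β-amino alcohol ligand, toluene) gives the γ-hydroxy ketone F2. Et3SiH and BF3·OEt2 at −78 °C close the all-cis tetrahydrofuran F3. Bu4NF gives the primary alcohol F4, and Dess–Martin oxidation gives the α-aryloxy aldehyde F5. A single Felkin–Anh addition of aryltitanium 15 to F5 then forms the aryl–C7 bond and comes back to the route at 19.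

Step 9. The C7 benzylic alcohol may ionise in competition with the hemiketal. The oxocarbenium ion may also lose its C3 proton to give the enol ether and reprotonate, which would scramble ring C3 before hydride capture. Fallback: the ring hydrogens are delivered by surface hydrogenation instead of ionic reduction. Setting out from 16, PPTS in toluene with 4 Å molecular sieves dehydrates the hemiketal to the cyclic enol ether F6. Hydrogenation (H2, Rh/Al2O3, EtOAc) should add to the face opposite the C4 methyl and C5 aryl groups and comes back to the route at 19.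

Step 5. Chemoselectivity may be lost by hydride transfer from the intermediate alkoxyborane to the γ-ketone, giving over-reduction. Fallback: the acid is carried to the aldehyde by acyl activation instead of hydride reduction. Setting out from 9, EtSH, EDC and DMAP give the S-ethyl thioester F7. HF·pyridine removes the silyl group to give the hydroxy thioester F8, and Dess–Martin oxidation gives the aldehyde thioester F9. Fukuyama reduction (Et3SiH, Pd/C, acetone) converts the thioester into the aldehyde and comes back to the route at 12.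

**Further compounds**

F1 | step 8 | (2S,3R)-4-(4-{[(2S)-1-{[tert-butyl(dimethyl)silyl]oxy}propan-2-yl]oxy}-3-methoxyphenyl)-2,3-dimethyl-4-oxobutanal | CC(C)(C)[Si](C)(C)OC[C@H](C)Oc1ccc(C(=O)[C@H](C)[C@H](C)C=O)cc1OC
F2 | step 8 | (2R,3S,4R)-1-(4-{[(2S)-1-{[tert-butyl(dimethyl)silyl]oxy}propan-2-yl]oxy}-3-methoxyphenyl)-4-(3,4-dimethoxyphenyl)-4-hydroxy-2,3-dimethylbutan-1-one | CC(C)(C)[Si](C)(C)OC[C@H](C)Oc1ccc(C(=O)[C@H](C)[C@H](C)[C@@H](O)c2ccc(OC)c(OC)c2)cc1OC
F3 | step 8 | tert-butyl{[(2S)-2-{4-[(2S,3R,4S,5R)-5-(3,4-dimethoxyphenyl)-3,4-dimethyloxolan-2-yl]-2-methoxyphenoxy}propyl]oxy}dimethylsilane | CC(C)(C)[Si](C)(C)OC[C@H](C)Oc1ccc([C@H]2O[C@@H](c3ccc(OC)c(OC)c3)[C@@H](C)[C@H]2C)cc1OC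
F4 | step 8 | (2S)-2-{4-[(2S,3R,4S,5R)-5-(3,4-dimethoxyphenyl)-3,4-dimethyloxolan-2-yl]-2-methoxyphenoxy}propan-1-ol | OC[C@H](C)Oc1ccc([C@H]2O[C@@H](c3ccc(OC)c(OC)c3)[C@@H](C)[C@H]2C)cc1OC
F5 | step 8 | (2S)-2-{4-[(2S,3R,4S,5R)-5-(3,4-dimethoxyphenyl)-3,4-dimethyloxolan-2-yl]-2-methoxyphenoxy}propanal | O=C[C@H](C)Oc1ccc([C@H]2O[C@@H](c3ccc(OC)c(OC)c3)[C@@H](C)[C@H]2C)cc1OC
F6 | step 9 | (1R,2S)-1-(3,4-dimethoxyphenyl)-2-{4-[(4S,5R)-5-(3,4-dimethoxyphenyl)-3,4-dimethyl-4,5-dihydrofuran-2-yl]-2-methoxyphenoxy}propan-1-ol | COc1ccc([C@@H](O)[C@H](C)Oc2ccc(C3=C(C)[C@H](C)[C@H](c4ccc(OC)c(OC)c4)O3)cc2OC)cc1OC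
F7 | step 5 | S-ethyl (2S,3R)-4-(4-{[(2S)-1-{[tert-butyl(dimethyl)silyl]oxy}propan-2-yl]oxy}-3-methoxyphenyl)-2,3-dimethyl-4-oxobutanethioate | CC(C)(C)[Si](C)(C)OC[C@H](C)Oc1ccc(C(=O)[C@H](C)[C@H](C)C(=O)SCC)cc1OC
F8 | step 5 | S-ethyl (2S,3R)-4-(4-{[(2S)-1-hydroxypropan-2-yl]oxy}-3-methoxyphenyl)-2,3-dimethyl-4-oxobutanethioate | OC[C@H](C)Oc1ccc(C(=O)[C@H](C)[C@H](C)C(=O)SCC)cc1OC
F9 | step 5 | S-ethyl (2S,3R)-4-(3-methoxy-4-{[(2S)-1-oxopropan-2-yl]oxy}phenyl)-2,3-dimethyl-4-oxobutanethioate | O=C[C@H](C)Oc1ccc(C(=O)[C@H](C)[C@H](C)C(=O)SCC)cc1OC
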